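## Retrosynthetic overview

- The N-oxide comes from the pyridine by N-oxidation, and the 4-methoxy group from O-methylation of a 4-pyridone.
- The pyridone ring (ring B) is closed last, by ammonia on an enaminone 1,3-diketone (N1–C2 and N1–C8a). The C2–C3 bond comes from α'-acetylation with a Weinreb amide.
- Key disconnection: C5–C1'. The β-carbon of cyclohexanone is used as a nucleophile, in the form of a chiral 1-aminoallyl anion, and is alkylated with (5-bromopentyl)benzene. This sets C5 and leaves the enamine double bond pointing at C4a.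
- That enamine is acylated at C4a in the same flask with methoxyacetyl chloride (C4a–C4).
- The aminoallyl precursor is made from 3-bromocyclohexene and (2R)-2-(methoxymethyl)pyrrolidine. The carbocycle (ring A) is bought; ring B is built on it.

Assumption: the facial sense of the auxiliary-controlled alkylation in step 2 follows the chelation model given there; if experiment shows the opposite sense, the enantiomeric auxiliary, equally available, is used with no other change.

## Route

Step 1
Reactants: 1 3-bromocyclohexene (racemic); 2 (2R)-2-(methoxymethyl)pyrrolidine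
Product: 3 (2R)-1-(cyclohex-2-en-1-yl)-2-(methoxymethyl)pyrrolidine (both epimers at the cyclohexenyl carbon)
Conditions: K2CO3 (2 equiv), MeCN, 0 °C to rt
Reagents that add atoms: none
Why: SN2 N-alkylation of the secondary amine by the allylic bromide; the new allylic centre forms as a mixture, which does not matter because it is erased by deprotonation in step 2.

Step 2
Reactants: 3 (2R)-1-(cyclohex-2-en-1-yl)-2-(methoxymethyl)pyrrolidine; 4 (5-bromopentyl)benzene; 5 methoxyacetyl chloride
Product: 8 2-methoxy-1-[(6R)-2-[(2R)-2-(methoxymethyl)pyrrolidin-1-yl]-6-(5-phenylpentyl)cyclohex-1-en-1-yl]ethan-1-one, via aminoallyllithium 6 (not isolated), via enamine 7 (not isolated)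
Conditions: s-BuLi (1.0 equiv), THF, −78 to −30 °C; 4 (1.0 equiv), −95 to −78 °C; 5 (1.2 equiv) then Et3N (1.5 equiv), −78 to 0 °C
Reagents that add atoms: none
Why: Proposed new method: s-BuLi, pre-complexed by the amine nitrogen and the ether oxygen, removes the allylic α-amino hydrogen to give the 1-aminoallyllithium 6 (a cyclohexanone β-carbanion, i.e. homoenolate, equivalent) with lithium held over the allyl face on the side of the methoxymethyl arm; the primary bromide 4 then attacks the unhindered γ-terminus anti to lithium (Re face with the 2R auxiliary; α-attack would create a quaternary centre), which sets C5 as R and leaves enamine 7 with its double bond regiospecifically toward C4a, where it is C-acylated by 5 (Stork enamine acylation); the closest known reaction type is the γ-alkylation of metalated chiral allylamines used as homoenolate equivalents, here extended to a cyclic ketone-derived system and coupled with enamine acylation.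

Step 3
Reactants: 8 2-methoxy-1-[(6R)-2-[(2R)-2-(methoxymethyl)pyrrolidin-1-yl]-6-(5-phenylpentyl)cyclohex-1-en-1-yl]ethan-1-one; 9 N-methoxy-N-methylacetamide
Product: 11 2-methoxy-1-[(6R)-2-[(2R)-2-(methoxymethyl)pyrrolidin-1-yl]-6-(5-phenylpentyl)cyclohex-1-en-1-yl]butane-1,3-dione (C2 epimers, largely enolised), via lithium enolate 10 (not isolated)
Conditions: LiN(i-Pr)2 (1.2 equiv), THF, −78 °C; 9 (1.3 equiv), −78 to 0 °C; aq NH4Cl
Reagents that add atoms: none
Why: Kinetic α'-deprotonation of the vinylogous amide at the methoxy-bearing CH2 (acidified and chelated by the α-oxygen) followed by Claisen-type C-acylation with a Weinreb amide, whose stable tetrahedral chelate prevents over-reaction; C5 is not acidic and is untouched.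

Step 4
Reactants: 11 2-methoxy-1-[(6R)-2-[(2R)-2-(methoxymethyl)pyrrolidin-1-yl]-6-(5-phenylpentyl)cyclohex-1-en-1-yl]butane-1,3-dione
Product: 12 (5R)-3-methoxy-2-methyl-5-(5-phenylpentyl)-5,6,7,8-tetrahydroquinolin-4(1H)-one
Conditions: NH4OAc (10 equiv), EtOH, 80 °C, sealed tube
Reagents that add atoms: ammonium acetate, CC(=O)[O-].[NH4+]
Why: 4-Pyridone synthesis from a 1,3,5-tricarbonyl equivalent, in which ammonia condenses with the methyl ketone and displaces the auxiliary amine by conjugate addition–elimination at the enaminone carbon, driven by aromatisation (the auxiliary 2 is recovered).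

Step 5
Reactants: 12 (5R)-3-methoxy-2-methyl-5-(5-phenylpentyl)-5,6,7,8-tetrahydroquinolin-4(1H)-one
Product: 13 (5R)-3,4-dimethoxy-2-methyl-5-(5-phenylpentyl)-5,6,7,8-tetrahydroquinoline
Conditions: MeI (1.5 equiv), Ag2CO3 (1.0 equiv), toluene, 40 °C, dark
Reagents that add atoms: iodomethane, CI
Why: Silver-salt O-alkylation of the ambident pyridone, helped by the nitrogen being flanked by the 2-methyl group and the C8 methylene, gives the 4-methoxypyridine.

Step 6
Reactants: 13 (5R)-3,4-dimethoxy-2-methyl-5-(5-phenylpentyl)-5,6,7,8-tetrahydroquinoline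
Product: 14 (5R)-3,4-dimethoxy-2-methyl-5-(5-phenylpentyl)-5,6,7,8-tetrahydroquinoline 1-oxide
Conditions: mCPBA (1.2 equiv), CH2Cl2, 0 °C to rt
Reagents that add atoms: mCPBA (3-chloroperoxybenzoic acid), OOC(=O)c1cccc(Cl)c1
Why: Peracid N-oxidation of the electron-rich pyridine, the only oxidisable site in the molecule, leaves the C5 stereocentre untouched.

## Compound list

1 | 3-bromocyclohexene (racemic) | BrC1C=CCCC1 | starting material
2 | (2R)-2-(methoxymethyl)pyrrolidine | COC[C@H]1CCCN1 | starting material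
3 | (2R)-1-(cyclohex-2-en-1-yl)-2-(methoxymethyl)pyrrolidine (epimers at the cyclohexenyl carbon) | COC[C@H]1CCCN1C1C=CCCC1 | intermediate
4 | (5-bromopentyl)benzene | BrCCCCCc1ccccc1 | starting material
5 | methoxyacetyl chloride | COCC(Cl)=O | starting material
6 | [1-[(2R)-2-(methoxymethyl)pyrrolidin-1-yl]cyclohex-2-en-1-yl]lithium (chelated 1-aminoallyllithium) | COC[C@H]1CCCN1C1([Li])C=CCCC1 | intermediate
7 | (2R)-2-(methoxymethyl)-1-[(3R)-3-(5-phenylpentyl)cyclohex-1-en-1-yl]pyrrolidine | COC[C@H]1CCCN1C1=C[C@H](CCCCCc2ccccc2)CCC1 | intermediate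
8 | 2-methoxy-1-[(6R)-2-[(2R)-2-(methoxymethyl)pyrrolidin-1-yl]-6-(5-phenylpentyl)cyclohex-1-en-1-yl]ethan-1-one | COCC(=O)C1=C(N2CCC[C@@H]2COC)CCC[C@H]1CCCCCc1ccccc1 | intermediate
9 | N-methoxy-N-methylacetamide | CC(=O)N(C)OC | starting material
10 | lithium enolate of 8 at the methoxymethylene carbon (geometry not assigned) | [Li]OC(=COC)C1=C(N2CCC[C@@H]2COC)CCC[C@H]1CCCCCc1ccccc1 | intermediate
11 | 2-methoxy-1-[(6R)-2-[(2R)-2-(methoxymethyl)pyrrolidin-1-yl]-6-(5-phenylpentyl)cyclohex-1-en-1-yl]butane-1,3-dione | CC(=O)C(OC)C(=O)C1=C(N2CCC[C@@H]2COC)CCC[C@H]1CCCCCc1ccccc1 | intermediate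
12 | (5R)-3-methoxy-2-methyl-5-(5-phenylpentyl)-5,6,7,8-tetrahydroquinolin-4(1H)-one | COc1c(C)[nH]c2c(c1=O)[C@H](CCCCCc1ccccc1)CCC2 | intermediate
13 | (5R)-3,4-dimethoxy-2-methyl-5-(5-phenylpentyl)-5,6,7,8-tetrahydroquinoline | COc1c(OC)c(C)nc2c1[C@H](CCCCCc1ccccc1)CCC2 | intermediate
14 | (5R)-3,4-dimethoxy-2-methyl-5-(5-phenylpentyl)-5,6,7,8-tetrahydroquinoline 1-oxide | COc1c(OC)c(C)[n+]([O-])c2c1[C@H](CCCCCc1ccccc1)CCC2 | target

## Step count and risks

Total steps: 6. Longest linear sequence: 6 steps (1 → 3 → 8 → 11 → 12 → 13 → 14).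

**Steps most likely to fail**

1. Step 2. Possible failures: deprotonation at the other allylic CH2 instead of the α-amino carbon, some α-alkylation, modest facial selectivity, or enamine isomerisation before acylation.
Fallback (sets out from 1, comes back at 12): the β-carbanion logic is kept, but a carbamate carbonyl directs the lithiation and an external chiral diamine sets the configuration. Compound 1 is used to N-alkylate tert-butyl (4-methoxyphenyl)carbamate (NaH, DMF) to give tert-butyl cyclohex-2-en-1-yl(4-methoxyphenyl)carbamate F1. Treatment with n-BuLi/sparteine (toluene, −78 °C; the enantiomer of the diamine that delivers the 3R product) and then 4 gives the γ-alkylated enecarbamate tert-butyl (4-methoxyphenyl)[(3R)-3-(5-phenylpentyl)cyclohex-1-en-1-yl]carbamate F2. MeLi (3 equiv, THF, −78 to 0 °C) strips the Boc group to release the regiodefined lithium azaenolate, which is C-acylated by methyl methoxyacetate to give 2-methoxy-1-[(6R)-2-(4-methoxyanilino)-6-(5-phenylpentyl)cyclohex-1-en-1-yl]ethan-1-one F3. α'-Acetylation (LiN(i-Pr)2, 2.3 equiv, then 9) gives 2-methoxy-1-[(6R)-2-(4-methoxyanilino)-6-(5-phenylpentyl)cyclohex-1-en-1-yl]butane-1,3-dione F4. NH4OAc in hot EtOH then closes the pyridone ring to 12 with loss of 4-methoxyaniline.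

2. Step 3. Possible failures: γ-deprotonation at the ring CH2 next to the amine-bearing carbon instead of α', or O-acylation.
Fallback (sets out from 8, comes back at 12): the order of bond formation is reversed so that no enolate regiochemistry is involved. NH4OAc in MeOH at 60 °C exchanges the auxiliary for NH2 to give 1-[(6R)-2-amino-6-(5-phenylpentyl)cyclohex-1-en-1-yl]-2-methoxyethan-1-one F5, with 2 recovered. N,N-Dimethylacetamide dimethyl acetal in toluene at 110 °C converts the NH2 into the amidine N'-[(3R)-2-(methoxyacetyl)-3-(5-phenylpentyl)cyclohex-1-en-1-yl]-N,N-dimethylethanimidamide F6. NaOMe in MeOH at 65 °C closes the C3–C2 bond by attack of the ketone enolate on the amidine carbon with loss of dimethylamine (an amidine analogue of the Camps cyclisation), giving 12.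

3. Step 5. Possible failures: N-methylation of the pyridone, or quaternisation of 13.
Fallback (sets out from 12, comes back at 14): the 4-oxygen is replaced and methoxide is introduced by substitution. POCl3 (90 °C) gives (5R)-4-chloro-3-methoxy-2-methyl-5-(5-phenylpentyl)-5,6,7,8-tetrahydroquinoline F7. mCPBA (CH2Cl2, rt) gives (5R)-4-chloro-3-methoxy-2-methyl-5-(5-phenylpentyl)-5,6,7,8-tetrahydroquinoline 1-oxide F8. NaOMe in MeOH at 65 °C displaces chloride at C4 by SNAr, activated by the N-oxide, and gives 14 directly, bypassing 13.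

Further compounds
F1 | step 2 | tert-butyl cyclohex-2-en-1-yl(4-methoxyphenyl)carbamate | COc1ccc(cc1)N(C1C=CCCC1)C(=O)OC(C)(C)C
F2 | step 2 | tert-butyl (4-methoxyphenyl)[(3R)-3-(5-phenylpentyl)cyclohex-1-en-1-yl]carbamate | COc1ccc(cc1)N(C(=O)OC(C)(C)C)C1=C[C@H](CCCCCc2ccccc2)CCC1
F3 | step 2 | 2-methoxy-1-[(6R)-2-(4-methoxyanilino)-6-(5-phenylpentyl)cyclohex-1-en-1-yl]ethan-1-one | COCC(=O)C1=C(Nc2ccc(OC)cc2)CCC[C@H]1CCCCCc1ccccc1
F4 | step 2 | 2-methoxy-1-[(6R)-2-(4-methoxyanilino)-6-(5-phenylpentyl)cyclohex-1-en-1-yl]butane-1,3-dione | CC(=O)C(OC)C(=O)C1=C(Nc2ccc(OC)cc2)CCC[C@H]1CCCCCc1ccccc1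
F5 | step 3 | 1-[(6R)-2-amino-6-(5-phenylpentyl)cyclohex-1-en-1-yl]-2-methoxyethan-1-one | COCC(=O)C1=C(N)CCC[C@H]1CCCCCc1ccccc1
F6 | step 3 | N'-[(3R)-2-(methoxyacetyl)-3-(5-phenylpentyl)cyclohex-1-en-1-yl]-N,N-dimethylethanimidamide | COCC(=O)C1=C(N=C(C)N(C)C)CCC[C@H]1CCCCCc1ccccc1
F7 | step 5 | (5R)-4-chloro-3-methoxy-2-methyl-5-(5-phenylpentyl)-5,6,7,8-tetrahydroquinoline | COc1c(C)nc2c(c1Cl)[C@H](CCCCCc1ccccc1)CCC2
F8 | step 5 | (5R)-4-chloro-3-methoxy-2-methyl-5-(5-phenylpentyl)-5,6,7,8-tetrahydroquinoline 1-oxide | COc1c(C)[n+]([O-])c2c(c1Cl)[C@H](CCCCCc1ccccc1)CCC2
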